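The late readings of the grey flask, which is the flask asked about, have stopped climbing: from 8.00 h to 25.0 h target moves from 23.7 % to 24.7 %, a step the size of the scatter.

| setting | grey | green | flask |
|---|---|---|---|
| starting material | 20 mM | 20 mM | 20 mM |
| second substrate | 20 mM | 30 mM | 20.0 mM |
| partner | 26 mM | 26 mM | 26.0 mM |
| free catalyst | 17 µM | 17 µM | 17 µM |
| temperature | 70 °C | 55 °C | 70 °C |
| remark | the very flask that is asked about, followed so far | run made earlier |  |
| time |  |  | 30 h |

- grey (time / h: target / %): 1.50: 10.1; 5.00: 23.9; 8.00: 23.7; 12.0: 25.9; 20.0: 27.2; 25.0: 24.7
- green (time / h: target / %): 2.00: 2.6; 5.00: 8.7; 8.00: 13.0; 12.0: 16.8; 20.0: 21.8; 25.0: 21.4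

(scatter of a reading: 1 percentage point)

- north: at 30 h take out 90 % of the target then present, then wait 2.5 d
- north-east: at 30 h raise the temperature by 15 K, then wait 2.5 d
- west: change nothing and wait 2.5 d more
- east: at 30 h add partner, 50.0 % of the amount charged, then wait 2.5 d
- north-west: at 30 h add free catalyst, 100 % of the amount charged, then wait 2.5 d

- target taken out counts as made
- additions bring no volume worth counting

1. target, in percent of the starting material first charged, at 30 h
2. which option adds most target ("none" when 2 percentage points or less is all one gets) (north / north-east / west / east / north-west / none)
3. target present, with what was taken out counted in, in percent of the starting material first charged, after west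
4. target present, with what was taken out counted in, in percent of the starting material first charged, after north-west

I turn the question round: what would have to be true for waiting, heating, taking out target or adding partner to pay at 30 h? Catalyst would have to be working then. But at the pace of the first reading, the 1 percentage point that the grey readings show from 8.00 h to 25.0 h would take 0.149 h, and they took 17.0 h, far longer. A shortage of reagent is no better. Taken one to one with partner, c(starting material) of 20 mM is the limiting reagent, smaller than the 26 mM of partner, yet target in the grey flask stops at 25.4 %, the mean of those late readings. So I take the catalyst to be lost, though a stop at equilibrium would look the same in these readings.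

I call that mean the dose share: the fraction of the starting material present that one charge of 17 µM turns into target before it stops. If catalyst is lost at its own pace while turnover follows c(starting material), with the other amounts taken as held, each equal charge takes the same fraction of what it finds. A second charge then brings the flask to 44.3 %, a gain of 19 points, well above the margin of 2 points.

The forecast gives 25.5 % (24.3 % to 26.8 %) for now, 25.5 % after west, and north-west as best, holding that “A fresh catalyst dose repeats the same integrated catalyst exposure”. Its 40 % (27 % to 44 %) after north-west is lower than my figure.

The flask gives 26.3 % now, 26.3 % after west and 46.2 % after north-west, so north-west is best, adding 20 points while west adds 0 points.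

    starting material + free catalyst ⇌ catalyst intermediate A (K = 110 M⁻¹, k = 12.0 M⁻¹ s⁻¹, Ea = 57.0 kJ mol⁻¹, ΔH = 6.00 kJ mol⁻¹)
    catalyst intermediate B → spent catalyst (k = 1.40 × 10⁻⁴ s⁻¹, Ea = 96.0 kJ mol⁻¹)
    partner + catalyst intermediate A → free catalyst + target (k = 64.0 M⁻¹ s⁻¹, Ea = 35.0 kJ mol⁻¹)
    partner + catalyst intermediate B → free catalyst + second product (k = 1.70 M⁻¹ s⁻¹, Ea = 67.0 kJ mol⁻¹)
    second substrate + free catalyst ⇌ catalyst intermediate B (K = 380 M⁻¹, k = 26.0 M⁻¹ s⁻¹, Ea = 38.0 kJ mol⁻¹, ΔH = −21.0 kJ mol⁻¹)
    (constants at 70 °C)

In this flask, the step from partner and catalyst intermediate A to target had 92 % of its turnover up to 30 h behind it by 6.00 h. By 15.0 h spent catalyst stood at 99.7 % of the catalyst charged and target at 26.3 %. The forecast after north-west is 6.2 points low, and my figure from the dose share falls 1.9 points short. With 0.043 mM of free catalyst from the start, counted as 2.53 charges given together, the dose share gives 52.3 %. That neighbour holds 54.3 % target at 30.0 h.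

All runs were generated by integration from invented constants.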